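The readings are simulated for an exercise; noise was put on by code.

Product at 6.0 h in the teal flask is what I had to foretell. There a solid substrate dissolves into starting material, which goes on with partner and initiator to product, and I also had to say how near saturation the solution then stands.

| setting | teal | green | flask |
|---|---|---|---|
| solid substrate | 14 mM | 9.4 mM | 14 mM |
| partner | 2 equiv | 2 equiv | 2.00 equiv |
| initiator | 10 mol% | 10 mol% | 10 mol% |
| remark | the very flask that is asked about, followed so far | run made earlier |  |
| time |  |  | 6.0 h |

teal run (percent of the solid substrate charged)

| time / min | product / % | starting material / % | solid substrate / % |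
|---|---|---|---|
| 8.00 | 2 | 0 | 98 |
| 15.0 | 1 | 0 | 98 |
| 30.0 | 0 | 0 | 94 |
| 60.0 | 5 | 2 | 98 |
| 120 | 10 | 0 | 88 |

green run (percent of the solid substrate charged)

| time / h | product / % | starting material / % | solid substrate / % |
|---|---|---|---|
| 0.833 | 3 | 1 | 97 |
| 1.50 | 9 | 0 | 92 |
| 2.50 | 15 | 0 | 87 |
| 3.00 | 19 | 1 | 80 |
| 4.00 | 22 | 0 | 75 |

(scatter of a reading: 2 percentage points)

- solid substrate is a solid; its amount is given per volume of the solution
- at the start none of the solid substrate is in solution
- starting material is what solid substrate becomes in solution
- starting material means what is dissolved; the solid is not counted in it

- product at 6.0 h, in percent of the solid substrate charged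
- concentration of starting material in solution at 6.0 h, in percent of saturation

I began with just the main step, solid passing to product at a fixed fraction of its charge per hour. The green run's last reading, at 4.00 h, showed 22 % product and 25.0 % of the solid gone. Their mean, 23.5 %, meant the green charge would pass in 17.0 h, and carried over unchanged this gave 35.3 % at 6.0 h.

Then I added dissolving. Dissolved starting material read no higher than 2 % in either run, so I took it to leave the solution as it came. Green product read at 3.00 h twice what it read at 1.50 h, so I took the amount per hour as steady over that stretch; as my own assumption, I then took dissolving as the rate-limiting step, giving a steady amount per hour whatever the charge while solid lasted. The emptying time, the hours a charge needs to pass wholly into product at that steady amount, then grows with the charge: 25.4 h for the teal flask. That gave 23.6 % product, against 7.87 % at 120 min, where teal read 10 %.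

Last came the rest. At one partner per product, I reckoned 11.8 % of the partner's charge used and 76.4 % of the solid remaining, so I kept that number. Having taken dissolving as the rate-limiting step, I put the solution far below saturation.

The forecast said 27 % and 95 %, holding that “the solution should be at or near saturation”. The flask gave 23.9 % and 0 %.

    solid substrate ⇌ starting material, rate k1*(cs1 - [starting material]) while solid is left; crystals form when [starting material] > cs1 (solubility = 2.10 mM, k = 0.00455 min⁻¹)
    partner + first chain carrier → product + second chain carrier (k = 80100 L mol⁻¹ s⁻¹)
    2 first chain carrier → ended chains (k = 7.00 × 10⁸ L mol⁻¹ s⁻¹)
    starting material + initiating radical → capped initiator + first chain carrier (k = 7.25 × 10⁵ L mol⁻¹ s⁻¹)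
    starting material + second chain carrier → by-product + first chain carrier (k = 22400 L mol⁻¹ s⁻¹)
    initiator → 2 initiating radical (k = 0.00332 min⁻¹)
    first chain carrier → ended carrier (k = 3360 min⁻¹)

At 3.00 h in the teal flask, starting material was made 1.00 times as fast as it was used, each step taken net, with 0 % of the charge dissolved and 87.7 % still solid. Product then stood at 12.0 %, half its value at 6.0 h. For the neighbour with 5.6 mM of solid substrate, the emptying time becomes 10.1 h, which gives 59.4 %; the computed flask gave 57.2 %.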